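## Retrosynthetic overview

1. The strategy rests on ring A being a polyketide-type resorcinol. With C1 as the carbon carrying the CH2CH2 bridge, C3 (OMe) and C5 (OH) are 1,3-related oxygens, C2 and C4 carry the 4-hydroxybenzyl groups, and C6 is unsubstituted, the site of a lost carboxyl.
2. Target ⇒ (decarboxylation, O-debenzylation, O-methylation at C3) a benzyl resorcylate with the carboxyl on C6 ⇒ (ring-A C1–C6 aldol bond and ester C–O bond) a dibenzylated diketo-dioxinone plus benzyl alcohol.
3. Diketo-dioxinone ⇒ (α′-acylation of a keto-dioxinone dianion) keto-dioxinone plus the ring-B 3-arylpropanoic acid; keto-dioxinone ⇒ 2,2,6-trimethyldioxinone by γ-benzylation, then γ-acylation with a 3-arylpropanoyl unit whose CH2Ar becomes the second benzyl group.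
4. Ring-B acid ⇒ benzyl–aryl Suzuki–Miyaura coupling of a 2-formylarylboronic acid with 4-(benzyloxy)benzyl chloride, then a reductive Knoevenagel two-carbon homologation.
5. Ring order: ring B and the three 4-oxygenated phenyl rings are bought; ring A is the only ring constructed (step 6), followed by methylation, hydrogenolysis and decarboxylation.

Key step: step 6

Remark: the target has no stereogenic element (it is achiral), so no configuration has to be controlled. The sp3 stereocentres that appear in the dioxinone and triketone intermediates are carried as mixtures and all end as aromatic carbons of ring A.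

## Route

Step 1
Reactants: 1 [4-(benzyloxy)-2-formylphenyl]boronic acid; 2 4-(benzyloxy)benzyl chloride
Product: 3 5-(benzyloxy)-2-[4-(benzyloxy)benzyl]benzaldehyde
Conditions: Pd(dppf)Cl2 (cat.), K3PO4, THF–H2O (10:1), 65 °C
Reagents that add atoms: none
Why: A Suzuki–Miyaura sp2–sp3 coupling in which the benzylic chloride adds oxidatively to Pd(0) with no β-hydrogen to lose, while the aldehyde and the benzyl ethers are inert to the mild phosphate base.

Step 2
Reactants: 3 5-(benzyloxy)-2-[4-(benzyloxy)benzyl]benzaldehyde; 4 Meldrum's acid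
Product: 7 3-{5-(benzyloxy)-2-[4-(benzyloxy)benzyl]phenyl}propanoic acid, via arylidene Meldrum's acid 5 (not isolated), via reduced Meldrum's acid adduct 6 (not isolated)
Conditions: HCO2H–Et3N (5:2), 95–100 °C
Reagents that add atoms: none
Why: A reductive Knoevenagel homologation in which condensation gives arylidene 5, triethylammonium formate transfers hydride to this highly electrophilic alkene to give 6, and 6 is cleaved and decarboxylated at this temperature to the propanoic acid, the aryl benzyl ethers being safe in the absence of a hydrogenation catalyst.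

Step 3
Reactants: 8 2,2,6-trimethyl-4H-1,3-dioxin-4-one; 2 4-(benzyloxy)benzyl chloride
Product: 10 6-{2-[4-(benzyloxy)phenyl]ethyl}-2,2-dimethyl-4H-1,3-dioxin-4-one, via lithium dienolate 9 (not isolated)
Conditions: 8 (1.3 equiv), LDA (1.3 equiv), THF–DMPU, −78 °C; then 2 (1.0 equiv), −78 → −20 °C
Reagents that add atoms: none
Why: Enolate alkylation of the lithium dienolate of the dioxinone, which reacts with reactive halides at the exocyclic γ-carbon; the small excess of dienolate should hold back double benzylation.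

Step 4
Reactants: 10 6-{2-[4-(benzyloxy)phenyl]ethyl}-2,2-dimethyl-4H-1,3-dioxin-4-one; 11 3-[4-(benzyloxy)phenyl]propanoic acid
Product: 14 6-{1,5-bis[4-(benzyloxy)phenyl]-3-oxopentan-2-yl}-2,2-dimethyl-4H-1,3-dioxin-4-one (racemic), via acyl imidazole 12 (not isolated), via lithium dienolate 13 (not isolated)
Conditions: 11, CDI, THF, rt (gives 12); separately 10 (2.0 equiv), LiHMDS (2.0 equiv), THF, −78 °C (gives 13); add 12 (1.0 equiv), −78 → −20 °C; AcOH quench
Reagents that add atoms: none
Why: A crossed Claisen-type C-acylation of the γ-lithiated dioxinone dienolate by an N-acylimidazole, the standard entry to keto-dioxinones (the second equivalent of 13 serves as base for the more acidic product and returns 10); the new CH stereocentre forms racemic and is later erased in ring A.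

Step 5
Reactants: 14 6-{1,5-bis[4-(benzyloxy)phenyl]-3-oxopentan-2-yl}-2,2-dimethyl-4H-1,3-dioxin-4-one; 7 3-{5-(benzyloxy)-2-[4-(benzyloxy)benzyl]phenyl}propanoic acid
Product: 17 6-{4-[4-(benzyloxy)benzyl]-1-[4-(benzyloxy)phenyl]-7-{5-(benzyloxy)-2-[4-(benzyloxy)benzyl]phenyl}-3,5-dioxoheptan-2-yl}-2,2-dimethyl-4H-1,3-dioxin-4-one (diastereomer mixture), via acyl imidazole 15 (not isolated), via dilithium dianion 16 (not isolated)
Conditions: 7, CDI, THF, rt (gives 15); separately 14, LDA (3.0 equiv), THF, −78 → −40 °C (gives 16); add 15 (1.0 equiv), −78 °C; AcOH quench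
Reagents that add atoms: none
Why: Acylation of a 1,3-dicarbonyl-type dianion, in which the second-formed, less stabilised α′-carbanion of 16 is the more nucleophilic site and is acylated by the N-acylimidazole to the 1,3-diketone; the second CH stereocentre forms without control, which does not matter because both centres become aromatic carbons.

Step 6
Reactants: 17 dibenzylated diketo-dioxinone (as above); 18 benzyl alcohol
Product: 22 benzyl 3,5-bis[4-(benzyloxy)benzyl]-6-(2-{5-(benzyloxy)-2-[4-(benzyloxy)benzyl]phenyl}ethyl)-2,4-dihydroxybenzoate, via acylketene 19 (not isolated), via triketo ester 20 (not isolated), via cyclic aldol 21 (not isolated)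
Conditions: 18 (5 equiv), PhMe, 110 °C; cool, Cs2CO3, THF, rt; then HCl (4 M in dioxane), rt
Reagents that add atoms: none
Why: Heating 17 should trigger a retro-hetero-Diels–Alder loss of acetone to acylketene 19, which excess benzyl alcohol converts into the 3,5,7-triketo ester 20 before the neighbouring enol can capture the ketene. Carbonate then deprotonates the C2 methylene of 20, the only unsubstituted 1,3-dicarbonyl carbon, and this carbon adds to the C7 ketone in a 6-(enolexo)-exo-trig aldol that forms the ring-A C1–C6 bond and closes ring A as cyclic aldol 21; acid-induced dehydration and two enolisations then aromatise it to 22. The closest known reaction is the biomimetic polyketide aldol aromatisation of triketo esters released from diketo-dioxinones, the standard route to resorcylates. No stereocentre survives, since the two benzylated sp3 carbons and the aldol carbinol all become aromatic carbons, so the diastereomer mixture of 17 converges on one product. The step needs C-aldol closure to win over 2-pyranone formation, Claisen closure and retro-Claisen cleavage: the benzyl groups make C4 and C6 poor nucleophiles whose only cyclisation modes give four-membered rings or a quaternary Claisen product, the C8 methylene is not acidic enough for carbonate, and benzyl alcohol as the only protic component makes any ester exchange degenerate.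

Step 7
Reactants: 22 benzyl 3,5-bis[4-(benzyloxy)benzyl]-6-(2-{5-(benzyloxy)-2-[4-(benzyloxy)benzyl]phenyl}ethyl)-2,4-dihydroxybenzoate
Product: 23 benzyl 3,5-bis[4-(benzyloxy)benzyl]-6-(2-{5-(benzyloxy)-2-[4-(benzyloxy)benzyl]phenyl}ethyl)-2-hydroxy-4-methoxybenzoate
Conditions: MeI (1.5 equiv), K2CO3, acetone, rt → 40 °C
Reagents that add atoms: iodomethane, CI
Why: A Williamson O-methylation that should be site-selective because the hydroxyl ortho to the ester is held in a hydrogen bond to the ester carbonyl and is far less acidic and nucleophilic than the para hydroxyl, as in the usual 4-O-alkylation of 2,4-dihydroxybenzoates.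

Step 8
Reactants: 23 benzyl 3,5-bis[4-(benzyloxy)benzyl]-6-(2-{5-(benzyloxy)-2-[4-(benzyloxy)benzyl]phenyl}ethyl)-2-hydroxy-4-methoxybenzoate
Product: 24 2-hydroxy-3,5-bis(4-hydroxybenzyl)-6-{2-[5-hydroxy-2-(4-hydroxybenzyl)phenyl]ethyl}-4-methoxybenzoic acid
Conditions: H2 (1 atm), 10% Pd/C, EtOAc–MeOH, rt
Reagents that add atoms: none
Why: Catalytic hydrogenolysis should cleave the four aryl benzyl ethers and the benzyl ester in one operation, while the diarylmethane and bibenzyl C–C bonds, the methyl ether and the arenes are stable at 1 atm over Pd/C.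

Step 9
Reactants: 24 2-hydroxy-3,5-bis(4-hydroxybenzyl)-6-{2-[5-hydroxy-2-(4-hydroxybenzyl)phenyl]ethyl}-4-methoxybenzoic acid
Product: 25 Bleochrin A, 2,4-bis(4-hydroxybenzyl)-5-{2-[5-hydroxy-2-(4-hydroxybenzyl)phenyl]ethyl}-3-methoxyphenol
Conditions: degassed DMF, 140 °C, Ar
Reagents that add atoms: none
Why: Thermal protodecarboxylation of an ortho-hydroxy, para-alkoxy benzoic acid, which proceeds by ipso-protonation through the keto tautomer (a β-keto acid) and is eased further by the two flanking substituents.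

## Compound list

1 | [4-(benzyloxy)-2-formylphenyl]boronic acid | O=Cc1cc(OCc2ccccc2)ccc1B(O)O | starting material
2 | 4-(benzyloxy)benzyl chloride | ClCc1ccc(OCc2ccccc2)cc1 | starting material
3 | 5-(benzyloxy)-2-[4-(benzyloxy)benzyl]benzaldehyde | O=Cc1cc(OCc2ccccc2)ccc1Cc1ccc(OCc2ccccc2)cc1 | intermediate
4 | Meldrum's acid (2,2-dimethyl-1,3-dioxane-4,6-dione) | CC1(C)OC(=O)CC(=O)O1 | starting material
5 | 5-{5-(benzyloxy)-2-[4-(benzyloxy)benzyl]benzylidene}-2,2-dimethyl-1,3-dioxane-4,6-dione | CC1(C)OC(=O)C(=Cc2cc(OCc3ccccc3)ccc2Cc2ccc(OCc3ccccc3)cc2)C(=O)O1 | intermediate (not isolated)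
6 | 5-{5-(benzyloxy)-2-[4-(benzyloxy)benzyl]benzyl}-2,2-dimethyl-1,3-dioxane-4,6-dione | CC1(C)OC(=O)C(Cc2cc(OCc3ccccc3)ccc2Cc2ccc(OCc3ccccc3)cc2)C(=O)O1 | intermediate (not isolated)
7 | 3-{5-(benzyloxy)-2-[4-(benzyloxy)benzyl]phenyl}propanoic acid | OC(=O)CCc1cc(OCc2ccccc2)ccc1Cc1ccc(OCc2ccccc2)cc1 | intermediate
8 | 2,2,6-trimethyl-4H-1,3-dioxin-4-one | CC1=CC(=O)OC(C)(C)O1 | starting material
9 | lithium 2,2-dimethyl-6-methylidene-6H-1,3-dioxin-4-olate (γ-dienolate of 8) | [Li]OC1=CC(=C)OC(C)(C)O1 | intermediate (not isolated)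
10 | 6-{2-[4-(benzyloxy)phenyl]ethyl}-2,2-dimethyl-4H-1,3-dioxin-4-one | CC1(C)OC(CCc2ccc(OCc3ccccc3)cc2)=CC(=O)O1 | intermediate
11 | 3-[4-(benzyloxy)phenyl]propanoic acid | OC(=O)CCc1ccc(OCc2ccccc2)cc1 | starting material
12 | 3-[4-(benzyloxy)phenyl]-1-(1H-imidazol-1-yl)propan-1-one | O=C(CCc1ccc(OCc2ccccc2)cc1)n1ccnc1 | intermediate (not isolated)
13 | lithium γ-dienolate of 10 | [Li]OC1=CC(=CCc2ccc(OCc3ccccc3)cc2)OC(C)(C)O1 | intermediate (not isolated)
14 | 6-{1,5-bis[4-(benzyloxy)phenyl]-3-oxopentan-2-yl}-2,2-dimethyl-4H-1,3-dioxin-4-one (racemic) | CC1(C)OC(=CC(=O)O1)C(Cc1ccc(OCc2ccccc2)cc1)C(=O)CCc1ccc(OCc2ccccc2)cc1 | intermediate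
15 | 3-{5-(benzyloxy)-2-[4-(benzyloxy)benzyl]phenyl}-1-(1H-imidazol-1-yl)propan-1-one | O=C(CCc1cc(OCc2ccccc2)ccc1Cc1ccc(OCc2ccccc2)cc1)n1ccnc1 | intermediate (not isolated)
16 | dilithium γ,α′-dianion of 14 | [Li]OC1=CC(=C(Cc2ccc(OCc3ccccc3)cc2)C(O[Li])=CCc2ccc(OCc3ccccc3)cc2)OC(C)(C)O1 | intermediate (not isolated)
17 | 6-{4-[4-(benzyloxy)benzyl]-1-[4-(benzyloxy)phenyl]-7-{5-(benzyloxy)-2-[4-(benzyloxy)benzyl]phenyl}-3,5-dioxoheptan-2-yl}-2,2-dimethyl-4H-1,3-dioxin-4-one (diastereomer mixture) | CC1(C)OC(=CC(=O)O1)C(Cc1ccc(OCc2ccccc2)cc1)C(=O)C(Cc1ccc(OCc2ccccc2)cc1)C(=O)CCc1cc(OCc2ccccc2)ccc1Cc1ccc(OCc2ccccc2)cc1 | intermediate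
18 | benzyl alcohol | OCc1ccccc1 | starting material
19 | acylketene: 4,6-bis[4-(benzyloxy)benzyl]-9-{5-(benzyloxy)-2-[4-(benzyloxy)benzyl]phenyl}nona-1-ene-1,3,5,7-tetraone | O=C=CC(=O)C(Cc1ccc(OCc2ccccc2)cc1)C(=O)C(Cc1ccc(OCc2ccccc2)cc1)C(=O)CCc1cc(OCc2ccccc2)ccc1Cc1ccc(OCc2ccccc2)cc1 | intermediate (not isolated)
20 | benzyl 4,6-bis[4-(benzyloxy)benzyl]-9-{5-(benzyloxy)-2-[4-(benzyloxy)benzyl]phenyl}-3,5,7-trioxononanoate | O=C(OCc1ccccc1)CC(=O)C(Cc1ccc(OCc2ccccc2)cc1)C(=O)C(Cc1ccc(OCc2ccccc2)cc1)C(=O)CCc1cc(OCc2ccccc2)ccc1Cc1ccc(OCc2ccccc2)cc1 | intermediate (not isolated)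
21 | benzyl 3,5-bis[4-(benzyloxy)benzyl]-2-(2-{5-(benzyloxy)-2-[4-(benzyloxy)benzyl]phenyl}ethyl)-2-hydroxy-4,6-dioxocyclohexane-1-carboxylate | O=C(OCc1ccccc1)C1C(=O)C(Cc2ccc(OCc3ccccc3)cc2)C(=O)C(Cc2ccc(OCc3ccccc3)cc2)C1(O)CCc1cc(OCc2ccccc2)ccc1Cc1ccc(OCc2ccccc2)cc1 | intermediate (not isolated)
22 | benzyl 3,5-bis[4-(benzyloxy)benzyl]-6-(2-{5-(benzyloxy)-2-[4-(benzyloxy)benzyl]phenyl}ethyl)-2,4-dihydroxybenzoate | O=C(OCc1ccccc1)c1c(O)c(Cc2ccc(OCc3ccccc3)cc2)c(O)c(Cc2ccc(OCc3ccccc3)cc2)c1CCc1cc(OCc2ccccc2)ccc1Cc1ccc(OCc2ccccc2)cc1 | intermediate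
23 | benzyl 3,5-bis[4-(benzyloxy)benzyl]-6-(2-{5-(benzyloxy)-2-[4-(benzyloxy)benzyl]phenyl}ethyl)-2-hydroxy-4-methoxybenzoate | O=C(OCc1ccccc1)c1c(O)c(Cc2ccc(OCc3ccccc3)cc2)c(OC)c(Cc2ccc(OCc3ccccc3)cc2)c1CCc1cc(OCc2ccccc2)ccc1Cc1ccc(OCc2ccccc2)cc1 | intermediate
24 | 2-hydroxy-3,5-bis(4-hydroxybenzyl)-6-{2-[5-hydroxy-2-(4-hydroxybenzyl)phenyl]ethyl}-4-methoxybenzoic acid | OC(=O)c1c(O)c(Cc2ccc(O)cc2)c(OC)c(Cc2ccc(O)cc2)c1CCc1cc(O)ccc1Cc1ccc(O)cc1 | intermediate
25 | Bleochrin A | COc1c(Cc2ccc(O)cc2)c(O)cc(CCc2cc(O)ccc2Cc2ccc(O)cc2)c1Cc1ccc(O)cc1 | target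

## Summary

Total step count: 9. Longest linear sequence: 7 steps (steps 3–9 from 8; equally steps 1, 2, 5–9 from 1).

Steps most likely to fail:

Step 6. After ketene capture the triketo ester may close through oxygen (2-pyranone formation with loss of benzyl alcohol) or fragment by retro-Claisen cleavage at a benzylated 1,3-diketone instead of undergoing the C-aldol. The fallback sets out from 17. It is heated in toluene at 110 °C without any alcohol, so that the acylketene is captured deliberately by the adjacent enol to give 6-{1-[4-(benzyloxy)phenyl]-5-{5-(benzyloxy)-2-[4-(benzyloxy)benzyl]phenyl}-3-oxopentan-2-yl}-5-[4-(benzyloxy)benzyl]-4-hydroxy-2H-pyran-2-one F1. F1 is then opened with magnesium benzyloxide in benzyl alcohol–THF, the chelating-alkoxide pyranone-to-resorcylate recyclisation. Mg(II) should hold the ring-opened triketo ester as a chelate and template the C2-to-C7 aldol, and acidification should complete aromatisation. The fallback comes back to the route at 22.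

Step 5. Proton transfer from the enolisable acyl imidazole or from the acidic diketone product may quench the dianion faster than C-acylation, or acylation may occur on oxygen. The fallback sets out from 15 and 14 and replaces the acylation by an aldol addition followed by oxidation. Acyl imidazole 15 is half-reduced with DIBAL-H at −78 °C to 3-{5-(benzyloxy)-2-[4-(benzyloxy)benzyl]phenyl}propanal F2. F2 is added at −78 °C to dianion 16 generated from 14 as before; the aldolate formed is not a proton source for remaining dianion. This should give 6-{4-[4-(benzyloxy)benzyl]-1-[4-(benzyloxy)phenyl]-7-{5-(benzyloxy)-2-[4-(benzyloxy)benzyl]phenyl}-5-hydroxy-3-oxoheptan-2-yl}-2,2-dimethyl-4H-1,3-dioxin-4-one F3 as a diastereomer mixture. Dess–Martin oxidation of the secondary alcohol then gives the 1,3-diketone, and the fallback comes back to the route at 17.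

Step 4. The γ-substituted dienolate 13 is more hindered than the parent dienolate and may be acylated slowly, on oxygen, or lose out to proton exchange with the product. The fallback sets out from 8 and 12 and inverts the order of the two bond formations. The parent dienolate 9 (from 8 with LiHMDS, −78 °C) is acylated with 12, the best-precedented form of this Claisen, to give 6-{4-[4-(benzyloxy)phenyl]-2-oxobutyl}-2,2-dimethyl-4H-1,3-dioxin-4-one F4. The doubly activated methylene of F4 is then mono-C-benzylated with 2 (NaH, THF–DMF, 0 °C), an alkylation of a stabilised 1,3-dicarbonyl-type anion. The fallback comes back to the route at 14.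

## Further compounds

F1 | step 6 | 6-{1-[4-(benzyloxy)phenyl]-5-{5-(benzyloxy)-2-[4-(benzyloxy)benzyl]phenyl}-3-oxopentan-2-yl}-5-[4-(benzyloxy)benzyl]-4-hydroxy-2H-pyran-2-one | O=C1C=C(O)C(Cc2ccc(OCc3ccccc3)cc2)=C(O1)C(Cc1ccc(OCc2ccccc2)cc1)C(=O)CCc1cc(OCc2ccccc2)ccc1Cc1ccc(OCc2ccccc2)cc1
F2 | step 5 | 3-{5-(benzyloxy)-2-[4-(benzyloxy)benzyl]phenyl}propanal | O=CCCc1cc(OCc2ccccc2)ccc1Cc1ccc(OCc2ccccc2)cc1
F3 | step 5 | 6-{4-[4-(benzyloxy)benzyl]-1-[4-(benzyloxy)phenyl]-7-{5-(benzyloxy)-2-[4-(benzyloxy)benzyl]phenyl}-5-hydroxy-3-oxoheptan-2-yl}-2,2-dimethyl-4H-1,3-dioxin-4-one | CC1(C)OC(=CC(=O)O1)C(Cc1ccc(OCc2ccccc2)cc1)C(=O)C(Cc1ccc(OCc2ccccc2)cc1)C(O)CCc1cc(OCc2ccccc2)ccc1Cc1ccc(OCc2ccccc2)cc1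
F4 | step 4 | 6-{4-[4-(benzyloxy)phenyl]-2-oxobutyl}-2,2-dimethyl-4H-1,3-dioxin-4-one | CC1(C)OC(CC(=O)CCc2ccc(OCc3ccccc3)cc2)=CC(=O)O1
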